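**Plan**

- Retrosynthetic cuts: first the bond from ring-B C5 to the vinyl carbon of the ring-D styryl arm; then, after joining the ring-B C2 oxygen to Cβ in thought, the Cα–C1(ring B) and O–Cβ bonds of the resulting trans-2,3-diaryl-2,3-dihydrobenzofuran; last the Cα=Cβ bond of the stilbene carrying rings A and C.
- Enabling feature: ring B (2-hydroxy-3-methoxy-5-styrylphenyl) is bound through C1 to the methine Cα and its C2 oxygen lies one atom (Cβ, the CH2 on ring C) short of a dihydrobenzofuran. Ring C (2,4-dihydroxyphenyl) has its C4–OH para to Cβ and ring A (4-hydroxy-3-methoxyphenyl) sits on Cα, so a 4-hydroxystilbene plus a methoxy quinone monoimide maps onto the skeleton.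
- Forward order: Horner–Wadsworth–Emmons olefination joins rings A and C; a Boc-aminophenol is oxidised to the ring-B quinone imide; the [3+2] annulation closes the only ring made in the route; hydrogenolysis reopens O–Cβ; the nitrogen at C5 is exchanged for the ring-D styryl group by Heck–Matsuda coupling; deacetylation finishes.
- Stereochemistry: the single stereocentre of the target (Cα, S) is set as C3 of the dihydrobenzofuran by a chiral phosphoric acid. C2 is a relay centre erased on ring opening. Both alkenes are E from the olefination and the Heck–Matsuda step.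

Key step: step 8

Assumption: the (R)-configured phosphoric acid is taken to deliver the (3S) centre; should the opposite sense be found, the (S)-acid is used with no other change.

**Route**

Step 1
Reactants: 1 (4-benzyloxy-3-methoxyphenyl)methanol
Product: 3 diethyl (4-benzyloxy-3-methoxybenzyl)phosphonate, via 4-benzyloxy-3-methoxybenzyl chloride 2 (not isolated)
Conditions: SOCl2, CH2Cl2, 0 °C to rt; evaporate; then P(OEt)3 (neat), 130 °C
Reagents that add atoms: triethyl phosphite, CCOP(OCC)OCC
Why: Thionyl chloride converts the electron-rich benzylic alcohol into the chloride, which undergoes a Michaelis–Arbuzov reaction with triethyl phosphite to give the benzylphosphonate with loss of chloroethane.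

Step 2
Reactants: 4 2,4-dihydroxybenzaldehyde
Product: 5 2-hydroxy-4-(methoxymethoxy)benzaldehyde
Conditions: MOMCl (1.1 equiv), K2CO3, acetone, 0 °C to rt
Reagents that add atoms: chloromethyl methyl ether, COCCl
Why: Williamson-type O-alkylation should take place only at the 4-hydroxyl, because the 2-hydroxyl is tied up in a hydrogen bond to the aldehyde and is the less acidic and less nucleophilic of the two.

Step 3
Reactants: 5 2-hydroxy-4-(methoxymethoxy)benzaldehyde
Product: 6 2-benzyloxy-4-(methoxymethoxy)benzaldehyde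
Conditions: BnBr, K2CO3, DMF, 60 °C
Reagents that add atoms: benzyl bromide, BrCc1ccccc1
Why: Williamson ether synthesis on the remaining chelated phenol proceeds in DMF with mild heating, and the acetal is stable to base.

Step 4
Reactants: 3 diethyl (4-benzyloxy-3-methoxybenzyl)phosphonate; 6 2-benzyloxy-4-(methoxymethoxy)benzaldehyde
Product: 7 (E)-2-benzyloxy-1-[2-(4-benzyloxy-3-methoxyphenyl)ethenyl]-4-(methoxymethoxy)benzene
Conditions: KOtBu, THF, 0 °C to rt
Reagents that add atoms: none
Why: Horner–Wadsworth–Emmons olefination of a benzylphosphonate anion with an aryl aldehyde gives the E-stilbene because the reversible addition funnels through the anti oxaphosphetane.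

Step 5
Reactants: 7 (E)-2-benzyloxy-1-[2-(4-benzyloxy-3-methoxyphenyl)ethenyl]-4-(methoxymethoxy)benzene
Product: 8 (E)-3-benzyloxy-4-[2-(4-benzyloxy-3-methoxyphenyl)ethenyl]phenol
Conditions: HCl (3 M aq), MeOH/THF, 40 °C
Reagents that add atoms: none
Why: Acid-catalysed acetal cleavage removes the methoxymethyl group alone and frees the ring-C 4-hydroxyl, since benzyl ethers and the E-alkene tolerate dilute acid in methanol.

Step 6
Reactants: 9 4-amino-2-methoxyphenol
Product: 10 tert-butyl (4-hydroxy-3-methoxyphenyl)carbamate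
Conditions: Boc2O, THF, rt, N2
Reagents that add atoms: di-tert-butyl dicarbonate, CC(C)(C)OC(=O)OC(=O)OC(C)(C)C
Why: Carbamate formation is chemoselective for nitrogen because, without added base, the aniline is far more nucleophilic than the phenol.

Step 7
Reactants: 10 tert-butyl (4-hydroxy-3-methoxyphenyl)carbamate
Product: 11 tert-butyl (3-methoxy-4-oxocyclohexa-2,5-dien-1-ylidene)carbamate
Conditions: PhI(OAc)2, CH2Cl2, 0 °C; cold NaHCO3 wash, used at once
Reagents that add atoms: none
Why: Two-electron oxidation of a para-(acylamino)phenol with a hypervalent iodine reagent is the standard entry to N-acyl and N-sulfonyl quinone monoimides.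

Step 8
Reactants: 8 (E)-3-benzyloxy-4-[2-(4-benzyloxy-3-methoxyphenyl)ethenyl]phenol; 11 tert-butyl (3-methoxy-4-oxocyclohexa-2,5-dien-1-ylidene)carbamate
Product: 13 tert-butyl [(2S,3S)-2-(2-benzyloxy-4-hydroxyphenyl)-3-(4-benzyloxy-3-methoxyphenyl)-7-methoxy-2,3-dihydrobenzofuran-5-yl]carbamate, via para-quinone methide adduct 12 (not isolated)
Conditions: (R)-TRIP [(R)-3,3'-bis(2,4,6-triisopropylphenyl)-1,1'-binaphthyl-2,2'-diyl hydrogen phosphate] (10 mol %), 4 Å MS, toluene/CH2Cl2 (4:1), −30 °C
Reagents that add atoms: none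
Why: Proposed new method: the phosphoric acid should hold the imide of 11 (through its acidic proton) and the free ring-C phenol of 8 (through its phosphoryl oxygen) in one assembly, so that the vinylogous phenol attacks through Cα at the unsubstituted ring carbon of 11 that flanks the carbonyl and lies β to the acyl-imine, and tautomerisation of the adduct gives the aminophenol para-quinone methide 12, whose new phenol oxygen then adds to Cβ. The closest known reaction type is the phosphoric-acid-catalysed formal [3+2] coupling of quinone monoimides with electron-rich styrenes and enecarbamates to 5-amino-2,3-dihydrobenzofurans, backed by Lewis-acid couplings of quinone monoimides with propenylarenes, but a 1,2-diaryl alkene has not been shown to take part. The one new ring, the dihydrofuran, closes by 5-exo-trig oxa-Michael addition of the phenol oxygen to the quinone methide carbon. C3 (Cα) is fixed in the C–C bond-forming event by the chiral phosphate, which leaves one face of the alkene open in the doubly hydrogen-bonded transition state, and C2 (Cβ) is fixed relative to C3 by the substrate, the reversible ring closure settling on the trans arrangement of the two aryl groups. The step needs Cα and not Cβ as the nucleophilic carbon and attack beside the carbonyl of 11 on the side away from the methoxy group: the free 4-OH and the 2-benzyloxy group of ring C drive electron density to Cα while the ring-A oxygen is masked as a benzyl ether, and the methoxy group of 11 occupies the other carbon beside the carbonyl.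

Step 9
Reactants: 13 tert-butyl [(2S,3S)-2-(2-benzyloxy-4-hydroxyphenyl)-3-(4-benzyloxy-3-methoxyphenyl)-7-methoxy-2,3-dihydrobenzofuran-5-yl]carbamate
Product: 14 tert-butyl {3-[(1S)-2-(2,4-dihydroxyphenyl)-1-(4-hydroxy-3-methoxyphenyl)ethyl]-4-hydroxy-5-methoxyphenyl}carbamate
Conditions: H2 (3 atm), Pd(OH)2/C, EtOH/EtOAc, AcOH (5 vol %), 40 °C
Reagents that add atoms: none
Why: Catalytic hydrogenolysis removes both benzyl ethers and cleaves the ring C2–O bond, a benzylic aryl ether activated by the ortho and para oxygens of ring C (the same bond type that opens when pterocarpans are hydrogenolysed to isoflavans), while C3 is not a site of bond breaking and the carbamate and methyl ethers are inert.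

Step 10
Reactants: 14 tert-butyl {3-[(1S)-2-(2,4-dihydroxyphenyl)-1-(4-hydroxy-3-methoxyphenyl)ethyl]-4-hydroxy-5-methoxyphenyl}carbamate
Product: 15 tert-butyl {4-acetoxy-3-[(1S)-1-(4-acetoxy-3-methoxyphenyl)-2-(2,4-diacetoxyphenyl)ethyl]-5-methoxyphenyl}carbamate
Conditions: Ac2O, pyridine, rt to 40 °C (no DMAP)
Reagents that add atoms: acetic anhydride, CC(=O)OC(C)=O
Why: Pyridine-mediated O-acetylation esterifies all four phenols, which shuts down azo coupling and oxidation later, and in the absence of an acyl-transfer catalyst the carbamate N–H is left alone.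

Step 11
Reactants: 15 tert-butyl {4-acetoxy-3-[(1S)-1-(4-acetoxy-3-methoxyphenyl)-2-(2,4-diacetoxyphenyl)ethyl]-5-methoxyphenyl}carbamate
Product: 16 4-acetoxy-3-[(1S)-1-(4-acetoxy-3-methoxyphenyl)-2-(2,4-diacetoxyphenyl)ethyl]-5-methoxyaniline
Conditions: CF3CO2H/CH2Cl2 (1:4), 0 °C to rt; NaHCO3 work-up
Reagents that add atoms: none
Why: Acidolysis of the tert-butyl carbamate releases the aniline with loss of 2-methylpropene and carbon dioxide, and aryl acetates are stable to anhydrous trifluoroacetic acid.

Step 12
Reactants: 17 3,5-dihydroxybenzaldehyde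
Product: 18 3,5-dihydroxystyrene (5-ethenylbenzene-1,3-diol)
Conditions: MePPh3Br (3.2 equiv), KOtBu (3.1 equiv), THF, 0 °C to rt; NH4Cl work-up; used without delay
Reagents that add atoms: methyltriphenylphosphonium bromide, C[P+](c1ccccc1)(c1ccccc1)c1ccccc1.[Br-]
Why: Wittig methylenation with excess ylide tolerates the phenols, which are merely deprotonated, and their meta position means the phenoxides do not deactivate the aldehyde by conjugation.

Step 13
Reactants: 18 3,5-dihydroxystyrene
Product: 19 3,5-diacetoxystyrene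
Conditions: Ac2O, Et3N, DMAP (cat.), CH2Cl2, 0 °C
Reagents that add atoms: acetic anhydride, CC(=O)OC(C)=O
Why: Standard O-acetylation caps both phenols so that the styrene cannot undergo azo coupling with the diazonium salt in the next step.

Step 14
Reactants: 16 4-acetoxy-3-[(1S)-1-(4-acetoxy-3-methoxyphenyl)-2-(2,4-diacetoxyphenyl)ethyl]-5-methoxyaniline; 19 3,5-diacetoxystyrene
Product: 21 hexaacetate of the target with (S) centre and (E) alkene, via arenediazonium tetrafluoroborate 20 (not isolated)
Conditions: NOBF4, MeCN, −30 to 0 °C; then 19 (1.5 equiv), Pd(OAc)2 (5 mol %), NaOAc, MeCN, rt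
Reagents that add atoms: none
Why: Nitrosonium tetrafluoroborate diazotises the aniline and the diazonium salt undergoes ligand-free Heck–Matsuda arylation at the terminal alkene carbon of the styrene, syn insertion followed by syn β-hydride elimination giving the E-stilbene under conditions that leave aryl acetates and the remote stereocentre untouched.

Step 15
Reactants: 21 hexaacetate of the target
Product: 22 4-[(2S)-2-(4-hydroxy-3-methoxyphenyl)-2-{2-hydroxy-3-methoxy-5-[(E)-2-(3,5-dihydroxyphenyl)ethenyl]phenyl}ethyl]benzene-1,3-diol (CNP0254096.1)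
Conditions: K2CO3 (0.5 equiv), degassed MeOH, 0 °C to rt, Ar; then Amberlite IR-120 (H+ form)
Reagents that add atoms: none
Why: Base-catalysed methanolysis (transesterification) strips the six aryl acetates under conditions too mild to deprotonate the diarylmethine carbon or isomerise the stilbene, and exclusion of air protects the polyphenol.

**Compound list**

1 | (4-benzyloxy-3-methoxyphenyl)methanol | COc1cc(CO)ccc1OCc1ccccc1 | starting material
2 | 4-benzyloxy-3-methoxybenzyl chloride | COc1cc(CCl)ccc1OCc1ccccc1 | intermediate (not isolated)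
3 | diethyl (4-benzyloxy-3-methoxybenzyl)phosphonate | CCOP(=O)(Cc1ccc(OCc2ccccc2)c(OC)c1)OCC | intermediate
4 | 2,4-dihydroxybenzaldehyde | O=Cc1ccc(O)cc1O | starting material
5 | 2-hydroxy-4-(methoxymethoxy)benzaldehyde | COCOc1ccc(C=O)c(O)c1 | intermediate
6 | 2-benzyloxy-4-(methoxymethoxy)benzaldehyde | COCOc1ccc(C=O)c(OCc2ccccc2)c1 | intermediate
7 | (E)-2-benzyloxy-1-[2-(4-benzyloxy-3-methoxyphenyl)ethenyl]-4-(methoxymethoxy)benzene | COCOc1ccc(/C=C/c2ccc(OCc3ccccc3)c(OC)c2)c(OCc2ccccc2)c1 | intermediate
8 | (E)-3-benzyloxy-4-[2-(4-benzyloxy-3-methoxyphenyl)ethenyl]phenol | COc1cc(/C=C/c2ccc(O)cc2OCc2ccccc2)ccc1OCc1ccccc1 | intermediate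
9 | 4-amino-2-methoxyphenol | COc1cc(N)ccc1O | starting material
10 | tert-butyl (4-hydroxy-3-methoxyphenyl)carbamate | COc1cc(NC(=O)OC(C)(C)C)ccc1O | intermediate
11 | tert-butyl (3-methoxy-4-oxocyclohexa-2,5-dien-1-ylidene)carbamate | COC1=CC(=NC(=O)OC(C)(C)C)C=CC1=O | intermediate
12 | tert-butyl {3-[(1S)-1-(4-benzyloxy-3-methoxyphenyl)-2-(2-benzyloxy-4-oxocyclohexa-2,5-dien-1-ylidene)ethyl]-4-hydroxy-5-methoxyphenyl}carbamate (exocyclic alkene geometry not fixed) | COc1cc([C@H](C=C2C=CC(=O)C=C2OCc2ccccc2)c2cc(NC(=O)OC(C)(C)C)cc(OC)c2O)ccc1OCc1ccccc1 | intermediate (not isolated)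
13 | tert-butyl [(2S,3S)-2-(2-benzyloxy-4-hydroxyphenyl)-3-(4-benzyloxy-3-methoxyphenyl)-7-methoxy-2,3-dihydrobenzofuran-5-yl]carbamate (trans) | COc1cc([C@@H]2[C@@H](c3ccc(O)cc3OCc3ccccc3)Oc3c(OC)cc(NC(=O)OC(C)(C)C)cc32)ccc1OCc1ccccc1 | intermediate
14 | tert-butyl {3-[(1S)-2-(2,4-dihydroxyphenyl)-1-(4-hydroxy-3-methoxyphenyl)ethyl]-4-hydroxy-5-methoxyphenyl}carbamate | COc1cc([C@H](Cc2ccc(O)cc2O)c2cc(NC(=O)OC(C)(C)C)cc(OC)c2O)ccc1O | intermediate
15 | tert-butyl {4-acetoxy-3-[(1S)-1-(4-acetoxy-3-methoxyphenyl)-2-(2,4-diacetoxyphenyl)ethyl]-5-methoxyphenyl}carbamate | COc1cc([C@H](Cc2ccc(OC(C)=O)cc2OC(C)=O)c2cc(NC(=O)OC(C)(C)C)cc(OC)c2OC(C)=O)ccc1OC(C)=O | intermediate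
16 | 4-acetoxy-3-[(1S)-1-(4-acetoxy-3-methoxyphenyl)-2-(2,4-diacetoxyphenyl)ethyl]-5-methoxyaniline | COc1cc([C@H](Cc2ccc(OC(C)=O)cc2OC(C)=O)c2cc(N)cc(OC)c2OC(C)=O)ccc1OC(C)=O | intermediate
17 | 3,5-dihydroxybenzaldehyde | O=Cc1cc(O)cc(O)c1 | starting material
18 | 3,5-dihydroxystyrene | C=Cc1cc(O)cc(O)c1 | intermediate
19 | 3,5-diacetoxystyrene | C=Cc1cc(OC(C)=O)cc(OC(C)=O)c1 | intermediate
20 | 4-acetoxy-3-[(1S)-1-(4-acetoxy-3-methoxyphenyl)-2-(2,4-diacetoxyphenyl)ethyl]-5-methoxybenzenediazonium tetrafluoroborate | COc1cc([C@H](Cc2ccc(OC(C)=O)cc2OC(C)=O)c2cc([N+]#N)cc(OC)c2OC(C)=O)ccc1OC(C)=O.F[B-](F)(F)F | intermediate (not isolated)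
21 | hexaacetate of the target: 4-acetoxy-3-[(1S)-1-(4-acetoxy-3-methoxyphenyl)-2-(2,4-diacetoxyphenyl)ethyl]-5-methoxy-1-[(E)-2-(3,5-diacetoxyphenyl)ethenyl]benzene | COc1cc([C@H](Cc2ccc(OC(C)=O)cc2OC(C)=O)c2cc(/C=C/c3cc(OC(C)=O)cc(OC(C)=O)c3)cc(OC)c2OC(C)=O)ccc1OC(C)=O | intermediate
22 | 4-[(2S)-2-(4-hydroxy-3-methoxyphenyl)-2-{2-hydroxy-3-methoxy-5-[(E)-2-(3,5-dihydroxyphenyl)ethenyl]phenyl}ethyl]benzene-1,3-diol | COc1cc([C@H](Cc2ccc(O)cc2O)c2cc(/C=C/c3cc(O)cc(O)c3)cc(OC)c2O)ccc1O | target

**Step count and risks**

Total step count: 15. Longest linear sequence: 10 steps (steps 2, 3, 4, 5, 8, 9, 10, 11, 14, 15, from 2,4-dihydroxybenzaldehyde).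

Steps most likely to fail:

1. Step 8. The chiral phosphate may discriminate the faces of Cα poorly, or C–C bond formation with the hindered 1,2-diaryl alkene may be so slow that electron transfer between the phenol and the imide, or arylation of ring C itself, takes over. The fallback sets out from 8 and 11 and gives up catalyst control. The coupling is run in the known Lewis-acid mode of quinone monoimide and arylalkene [3+2] annulation (BF3·OEt2, CH2Cl2, −78 °C). This should give the racemic trans-dihydrobenzofuran, that is 13 together with its mirror image, tert-butyl [(2R,3R)-2-(2-benzyloxy-4-hydroxyphenyl)-3-(4-benzyloxy-3-methoxyphenyl)-7-methoxy-2,3-dihydrobenzofuran-5-yl]carbamate F1. The enantiomers are separated by preparative supercritical-fluid chromatography on a chiral stationary phase, and the route is rejoined at 13.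

2. Step 9. Debenzylation may run ahead and leave the cyclic C2–O bond uncleaved, or the catalyst may be slowed by the carbamate and the polyphenol. The fallback sets out from 13 and opens the ring by ionic hydrogenation instead (Et3SiH, CF3CO2H, CH2Cl2, 0 °C). The C2–O bond ionises to the benzylic cation stabilised by ring C and is reduced by hydride; excess silane and low temperature are used so that hydride capture outruns loss of the Cα proton. The Boc group falls off in the same flask, giving 4-amino-2-[(1S)-2-(2-benzyloxy-4-hydroxyphenyl)-1-(4-benzyloxy-3-methoxyphenyl)ethyl]-6-methoxyphenol F2. Nitrogen is re-protected (Boc2O, THF, rt) to tert-butyl {3-[(1S)-2-(2-benzyloxy-4-hydroxyphenyl)-1-(4-benzyloxy-3-methoxyphenyl)ethyl]-4-hydroxy-5-methoxyphenyl}carbamate F3. Plain O-debenzylation (H2, Pd/C, EtOAc/MeOH, rt) then rejoins the route at 14.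

3. Step 14. The diazonium group may be lost by reduction or solvolysis before migratory insertion, or the palladium may be deactivated, so that the styryl arm is not attached. The fallback sets out from 16 and replaces the diazonium coupling by a halide coupling. Diazotisation–iodination (p-TsOH·H2O, NaNO2, KI, MeCN/H2O, 10 °C to rt) gives the aryl iodide 4-acetoxy-3-[(1S)-1-(4-acetoxy-3-methoxyphenyl)-2-(2,4-diacetoxyphenyl)ethyl]-1-iodo-5-methoxybenzene F4. A conventional Mizoroki–Heck reaction with 19 (Pd(OAc)2, P(o-tol)3, Et3N, DMF, 90 °C), a coupling established for acetoxystyrenes and acetoxy-substituted aryl iodides, rejoins the route at 21.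

**Further compounds**

F1 | step 8 | tert-butyl [(2R,3R)-2-(2-benzyloxy-4-hydroxyphenyl)-3-(4-benzyloxy-3-methoxyphenyl)-7-methoxy-2,3-dihydrobenzofuran-5-yl]carbamate | COc1cc([C@H]2[C@H](c3ccc(O)cc3OCc3ccccc3)Oc3c(OC)cc(NC(=O)OC(C)(C)C)cc32)ccc1OCc1ccccc1
F2 | step 9 | 4-amino-2-[(1S)-2-(2-benzyloxy-4-hydroxyphenyl)-1-(4-benzyloxy-3-methoxyphenyl)ethyl]-6-methoxyphenol | COc1cc([C@H](Cc2ccc(O)cc2OCc2ccccc2)c2cc(N)cc(OC)c2O)ccc1OCc1ccccc1
F3 | step 9 | tert-butyl {3-[(1S)-2-(2-benzyloxy-4-hydroxyphenyl)-1-(4-benzyloxy-3-methoxyphenyl)ethyl]-4-hydroxy-5-methoxyphenyl}carbamate | COc1cc([C@H](Cc2ccc(O)cc2OCc2ccccc2)c2cc(NC(=O)OC(C)(C)C)cc(OC)c2O)ccc1OCc1ccccc1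
F4 | step 14 | 4-acetoxy-3-[(1S)-1-(4-acetoxy-3-methoxyphenyl)-2-(2,4-diacetoxyphenyl)ethyl]-1-iodo-5-methoxybenzene | COc1cc([C@H](Cc2ccc(OC(C)=O)cc2OC(C)=O)c2cc(I)cc(OC)c2OC(C)=O)ccc1OC(C)=O
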